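The hydroazulene is traced back to a decalin by undoing two bonds at once, C1–C5 and C10–O. The feature exploited is C10 of the seven-membered ring, a tertiary carbinol (α-OH, β-CH3) whose neighbour C1 bears an α-hydrogen and belongs to a five-membered ring oxygenated at C3/C4. Irradiation of a cross-conjugated dienone in aqueous acetic acid contracts ring A, enlarges ring B and sets C1 and C10 in a single operation. The precursor is an eudesma-1,4-dien-3-one with 10β-methyl, 7β-isopropyl, a free 8β-hydroxyl and a C4 methyl group, built from (R)-carvone and ethyl vinyl ketone. A suprafacial diazene shift then sets H5β; esterification, α-epoxidation and desilylation complete the target.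

Key step: step 9

Remarks on the chemistry:
- β is the face of the C10 methyl group. Monocyclic compounds keep carvone numbering (C1 carbonyl carbon, C2 methyl-bearing, C5 isopropyl-bearing). Decalins use eudesmane numbering and hydroazulenes use guaiane numbering.
- The methyl-bearing centre created in step 4 is carried as a mixture of epimers and left open in the SMILES, because step 6 makes it trigonal again.
- The boron-bound intermediates of step 11 are drawn free of boron.
- The 8β-hydroxyl of the dienone is left unprotected. It sits 1,3 to C10 on the front face, so it cannot reach the rear lobe that water attacks, and it tolerates DDQ.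

Step 1
Reactants: 1 (R)-carvone
Product: 2 (R)-carvotanacetone = (5R)-2-methyl-5-(propan-2-yl)cyclohex-2-en-1-one
Conditions: H2 (1 atm), RhCl(PPh3)3 (cat.), toluene, rt
Reagents that add atoms: none
Why: Homogeneous hydrogenation with RhCl(PPh3)3 reduces only the unhindered 1,1-disubstituted alkene and not the conjugated trisubstituted one, and it does so without double-bond migration, so C5 keeps its configuration and the side chain is safe from the oxidant of step 3.

Step 2
Reactants: 2 (R)-carvotanacetone
Product: 3 (9R)-6-methyl-9-(propan-2-yl)-1,4-dioxaspiro[4.5]dec-6-ene (ethylene ketal of 2)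
Conditions: TMSOCH2CH2OTMS, TMSOTf (cat.), CH2Cl2, −78 to −20 °C
Reagents that add atoms: 1,2-bis(trimethylsilyloxy)ethane, C[Si](C)(C)OCCO[Si](C)(C)C
Why: Ketalisation under aprotic silyl triflate catalysis forms no dienol at low temperature, so the C2=C3 bond stays in place and C5 is untouched, while the ketal blocks C1, masks the carbonyl group and rules out later aromatisation.

Step 3
Reactants: 3 ethylene ketal of carvotanacetone
Product: 4 (9R)-6-methyl-9-(propan-2-yl)-1,4-dioxaspiro[4.5]dec-6-en-8-one (carvone C4 now a ketone)
Conditions: CrO3, 3,5-dimethylpyrazole, CH2Cl2, −20 °C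
Reagents that add atoms: chromium trioxide, O=[Cr](=O)=O
Why: In this allylic oxidation with the CrO3·3,5-dimethylpyrazole complex, C1 is blocked and the ring methylene C4 is the only secondary allylic position, so it is oxidised to the enone in preference to the vinylic methyl group under cold, near-neutral conditions that do not enolise the new ketone toward C5.

Step 4
Reactants: 4 enone ketal
Product: 5 (9R)-6-methyl-9-(propan-2-yl)-1,4-dioxaspiro[4.5]decan-8-one (both C6 epimers)
Conditions: H2 (1 atm), Pd/C, EtOAc, rt
Reagents that add atoms: none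
Why: Heterogeneous catalytic hydrogenation saturates the enone C=C bond in a neutral medium that leaves the isopropyl-bearing centre (now α to a ketone) unchanged, and the new methyl-bearing centre is of no consequence because step 6 erases it.

Step 5
Reactants: 5 keto ketal
Product: 7 (4R,5R)-4-hydroxy-2-methyl-5-(propan-2-yl)cyclohexan-1-one (both C2 epimers), via hydroxy ketal 6 (not isolated)
Conditions: LiBH(s-Bu)3, THF, −78 °C; then 2 M aq. HCl, THF, rt
Reagents that add atoms: water, O
Why: In this ketone reduction the bulky trialkylborohydride attacks equatorially on the chair with equatorial isopropyl and gives the axial alcohol cis to the isopropyl group (the menthone-to-neomenthol pattern), which sets the future 8β-carbinol, and aqueous acid then hydrolyses the dioxolane.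

Step 6
Reactants: 7 cis-hydroxy ketone; 8 (R)-1-phenylethylamine; 9 ethyl vinyl ketone
Product: 12 (2R,4R,5R)-4-hydroxy-2-methyl-2-(3-oxopentyl)-5-(propan-2-yl)cyclohexan-1-one, via ketimine 10 (not isolated), via Michael adduct ketimine 11 (not isolated)
Conditions: 8, TsOH (cat.), toluene, reflux (Dean–Stark); then 9, THF, 40 °C; then 20% aq. AcOH, rt
Reagents that add atoms: water, O
Why: In this asymmetric Michael addition of a chiral imine through its more substituted secondary enamine tautomer (first half of a Robinson annulation), the (R)-1-phenylethyl group shields the β face in the compact aza-ene-like transition state and the axial hydroxyl 1,3 to the reacting carbon blocks the same face, so the enone bonds from the α face, the methyl group ends β (future C10), and mild acid hydrolyses 11 and returns the amine.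

Step 7
Reactants: 12 diketone
Product: 14 8β-hydroxyeudesm-4-en-3-one (7β-isopropyl and 10β-methyl), via ketol 13 (not isolated)
Conditions: NaOMe (cat.), MeOH, rt to 50 °C
Reagents that add atoms: none
Why: In this intramolecular aldol condensation (second half of the Robinson annulation) the ethyl ketone enolises toward its CH2 group and attacks the ring carbonyl in a 6-enolexo closure of ring A, ketol 13 loses water to the tetrasubstituted enone, and none of the three existing centres is enolisable.

Step 8
Reactants: 14 8β-hydroxyeudesm-4-en-3-one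
Product: 15 8β-hydroxyeudesma-1,4-dien-3-one (7β-isopropyl and 10β-methyl)
Conditions: DDQ, 1,4-dioxane, reflux
Reagents that add atoms: none
Why: In DDQ dehydrogenation without added acid, hydride is taken from C1 of the kinetically formed 2,4-dienol, the usual course for 4-en-3-ones, which gives the C1=C2 bond, and the unactivated secondary alcohol is not oxidised.

Step 9
Reactants: 15 8β-hydroxyeudesma-1,4-dien-3-one
Product: 17 8β,10α-dihydroxy-1αH-guai-4-en-3-one, via oxyallyl zwitterion 16 (not isolated)
Conditions: hν (medium-pressure Hg lamp, Pyrex filter), AcOH/H2O 1:1, Ar, 15–20 °C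
Reagents that add atoms: water, O
Why: This is the photorearrangement of a cross-conjugated cyclohexadienone in protic acid, the type by which santonin gives isophotosantonic lactone: n–π* excitation and intersystem crossing let the two β-carbons C1 and C5 bond, and spin inversion gives zwitterion 16, which holds a C1–C5–C10 cyclopropane. Acetic acid protonates the oxygen, and the hydroxyallyl cation draws in the C5–C10 σ bond while water enters at the rear lobe of C10, an SN2-like cyclopropylcarbinyl opening. The five-membered ring is closed by transannular C1–C5 bonding across ring A (ring contraction), whereas the seven-membered ring is not cyclised but arises by enlargement of ring B by one atom (C1) when the bond it shares with the cyclopropane breaks. C1 is fixed because ring B can only be cis-fused to the cyclopropane, which forces C10 to rise on the face of its own methyl group and leaves H1 α, and C10 is fixed by inversion, giving 10α-OH and 10β-CH3. The step needs cleavage of C5–C10 rather than of C1–C10 (spiro ketone) or a 1,4-shift (lumiketone), and this is secured by the C4 methyl group, which localises the positive charge on C4 next to C5, and by the protic medium, which intercepts 16 before it can shift. The free 8β-hydroxyl lies 1,3 to C10 on the front face and cannot compete with water.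

Step 10
Reactants: 17 8β,10α-dihydroxy-1αH-guai-4-en-3-one
Product: 18 (E)-tosylhydrazone of 17
Conditions: TsNHNH2, EtOH, 60 °C
Reagents that add atoms: 4-methylbenzenesulfonohydrazide, Cc1ccc(cc1)S(=O)(=O)NN
Why: The ketone condenses with the sulfonyl hydrazide so that the NHTs group settles on the open C2 side, the fully substituted β-carbon C5 rules out conjugate addition, and the medium is too mild to ionise the tertiary alcohol.

Step 11
Reactants: 18 tosylhydrazone
Product: 21 1αH,5βH-guai-3-ene-8β,10α-diol, via allylic tosylhydrazine 19 (not isolated), via allylic diazene 20 (not isolated)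
Conditions: catecholborane (excess), CHCl3, −10 to 0 °C; then NaOAc·3H2O, reflux
Reagents that add atoms: none
Why: In this catecholborane reduction of an α,β-unsaturated tosylhydrazone with alkene transposition (allylic diazene retro-ene rearrangement), hydride reaches C3 from the α face because C10 and its methyl group stand over the β face of the flat five-membered ring, acetate releases sulfinate from 19, and β-diazene 20 hands its hydrogen suprafacially to C5 while N2 leaves and the double bond moves to C3=C4, which sets H5β (trans fusion) stereospecifically instead of leaving it to an external proton source that would come from the open α face.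

Step 12
Reactants: 22 vanillic acid
Product: 24 4-(tert-butyldimethylsilyloxy)-3-methoxybenzoic acid, via silyl ester 23 (not isolated)
Conditions: TBSCl, imidazole, DMF, rt; then AcOH/THF/H2O, rt
Reagents that add atoms: tert-butyldimethylsilyl chloride, CC(C)(C)[Si](C)(C)Cl
Why: Both acidic OH groups are silylated and the far more labile silyl ester is then hydrolysed selectively, which leaves the aryl silyl ether in place.

Step 13
Reactants: 21 1αH,5βH-guai-3-ene-8β,10α-diol; 24 4-(tert-butyldimethylsilyloxy)-3-methoxybenzoic acid
Product: 25 10α-hydroxy-1αH,5βH-guai-3-en-8β-yl 4-(tert-butyldimethylsilyloxy)-3-methoxybenzoate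
Conditions: DCC, DMAP, CH2Cl2, rt to reflux
Reagents that add atoms: none
Why: In this Steglich esterification the DMAP-bound acyl donor acylates the secondary 8β-hydroxyl at oxygen with retention, the tertiary C10 hydroxyl is inert, and the masked phenol cannot self-condense.

Step 14
Reactants: 25 guai-3-enyl ester
Product: 26 3α,4α-epoxy-10α-hydroxy-1αH,5βH-guaian-8β-yl 4-(tert-butyldimethylsilyloxy)-3-methoxybenzoate
Conditions: DMDO (acetone solution), CH2Cl2, −20 to 0 °C
Reagents that add atoms: dimethyldioxirane, CC1(C)OO1
Why: In this dioxirane epoxidation (concerted spiro oxygen transfer, neutral medium) the trans fusion locks the cyclopentene as an envelope with C1 tipped toward the α face, so attack from α is staggered against the allylic bonds whereas the β face presents the pseudoaxial H5 and H2β and the C10 methyl group, and the C10 hydroxyl at the ring edge can hydrogen-bond to the oxidant only on the α side, which places the oxygen α at C3 and C4.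

Step 15
Reactants: 26 silylated epoxy ester
Product: 27 3α,4α-epoxy-10α-hydroxy-1αH,5βH-guaian-8β-yl 4-hydroxy-3-methoxybenzoate (target CNP0136245.2)
Conditions: TBAF, AcOH, THF, 0 °C
Reagents that add atoms: none
Why: Fluoride cleaves the aryl silyl ether within minutes, acetic acid buffers the phenoxide so that ester and epoxide survive, and the α-hydroxyl cannot open the α-epoxide from its rear side.

Compound list
1 | (R)-carvone | CC1=CC[C@H](CC1=O)C(C)=C | starting material
2 | (R)-carvotanacetone, (5R)-2-methyl-5-(propan-2-yl)cyclohex-2-en-1-one | CC1=CC[C@H](CC1=O)C(C)C | intermediate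
3 | (9R)-6-methyl-9-(propan-2-yl)-1,4-dioxaspiro[4.5]dec-6-ene | CC1=CC[C@H](CC12OCCO2)C(C)C | intermediate
4 | (9R)-6-methyl-9-(propan-2-yl)-1,4-dioxaspiro[4.5]dec-6-en-8-one | CC1=CC(=O)[C@H](CC12OCCO2)C(C)C | intermediate
5 | (9R)-6-methyl-9-(propan-2-yl)-1,4-dioxaspiro[4.5]decan-8-one, C6 epimers | CC1CC(=O)[C@H](CC12OCCO2)C(C)C | intermediate
6 | (8R,9R)-6-methyl-9-(propan-2-yl)-1,4-dioxaspiro[4.5]decan-8-ol, OH cis to isopropyl, C6 epimers | CC1C[C@@H](O)[C@H](CC12OCCO2)C(C)C | intermediate (not isolated)
7 | (4R,5R)-4-hydroxy-2-methyl-5-(propan-2-yl)cyclohexan-1-one, C2 epimers | O[C@@H]1CC(C)C(=O)C[C@@H]1C(C)C | intermediate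
8 | (R)-1-phenylethylamine | C[C@@H](N)c1ccccc1 | starting material
9 | ethyl vinyl ketone | CCC(=O)C=C | starting material
10 | N-[(1R)-1-phenylethyl] ketimine of 7 | O[C@@H]1CC(C)C(=N[C@H](C)c2ccccc2)C[C@@H]1C(C)C | intermediate (not isolated)
11 | N-[(1R)-1-phenylethyl] ketimine of 12 | O[C@@H]1C[C@@](C)(CCC(=O)CC)C(=N[C@H](C)c2ccccc2)C[C@@H]1C(C)C | intermediate (not isolated)
12 | (2R,4R,5R)-4-hydroxy-2-methyl-2-(3-oxopentyl)-5-(propan-2-yl)cyclohexan-1-one | O[C@@H]1C[C@@](C)(CCC(=O)CC)C(=O)C[C@@H]1C(C)C | intermediate
13 | 5,8β-dihydroxyeudesman-3-one (ketol, C4 and C5 open) | O[C@@H]1C[C@@]2(C)CCC(=O)C(C)C2(O)C[C@@H]1C(C)C | intermediate (not isolated)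
14 | 8β-hydroxyeudesm-4-en-3-one (7β-isopropyl, 10β-methyl) | O[C@@H]1C[C@@]2(C)CCC(=O)C(C)=C2C[C@@H]1C(C)C | intermediate
15 | 8β-hydroxyeudesma-1,4-dien-3-one (7β-isopropyl, 10β-methyl) | O[C@@H]1C[C@@]2(C)C=CC(=O)C(C)=C2C[C@@H]1C(C)C | intermediate
16 | oxyallyl zwitterion with C1–C5–C10 cyclopropane, C10 on the β face, H1 α | O[C@@H]1C[C@@]2(C)[C@@H]3C=C([O-])[C+](C)[C@]23C[C@@H]1C(C)C | intermediate (not isolated)
17 | 8β,10α-dihydroxy-1αH-guai-4-en-3-one | O[C@@H]1C[C@@](C)(O)[C@@H]2CC(=O)C(C)=C2C[C@@H]1C(C)C | intermediate
18 | (E)-tosylhydrazone of 17 | O[C@@H]1C[C@@](C)(O)[C@@H]2C/C(=N\NS(=O)(=O)c3ccc(C)cc3)C(C)=C2C[C@@H]1C(C)C | intermediate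
19 | 3β-(2-tosylhydrazinyl)-1αH-guai-4-ene-8β,10α-diol | O[C@@H]1C[C@@](C)(O)[C@@H]2C[C@H](NNS(=O)(=O)c3ccc(C)cc3)C(C)=C2C[C@@H]1C(C)C | intermediate (not isolated)
20 | 3β-diazenyl-1αH-guai-4-ene-8β,10α-diol | O[C@@H]1C[C@@](C)(O)[C@@H]2C[C@H](N=N)C(C)=C2C[C@@H]1C(C)C | intermediate (not isolated)
21 | 1αH,5βH-guai-3-ene-8β,10α-diol | O[C@@H]1C[C@@](C)(O)[C@@H]2CC=C(C)[C@H]2C[C@@H]1C(C)C | intermediate
22 | vanillic acid | COc1cc(C(=O)O)ccc1O | starting material
23 | tert-butyldimethylsilyl 4-(tert-butyldimethylsilyloxy)-3-methoxybenzoate | COc1cc(C(=O)O[Si](C)(C)C(C)(C)C)ccc1O[Si](C)(C)C(C)(C)C | intermediate (not isolated)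
24 | 4-(tert-butyldimethylsilyloxy)-3-methoxybenzoic acid | COc1cc(C(=O)O)ccc1O[Si](C)(C)C(C)(C)C | intermediate
25 | 10α-hydroxy-1αH,5βH-guai-3-en-8β-yl 4-(tert-butyldimethylsilyloxy)-3-methoxybenzoate | COc1cc(C(=O)O[C@@H]2C[C@@](C)(O)[C@@H]3CC=C(C)[C@H]3C[C@@H]2C(C)C)ccc1O[Si](C)(C)C(C)(C)C | intermediate
26 | 3α,4α-epoxy-10α-hydroxy-1αH,5βH-guaian-8β-yl 4-(tert-butyldimethylsilyloxy)-3-methoxybenzoate | COc1cc(C(=O)O[C@@H]2C[C@@](C)(O)[C@@H]3C[C@H]4O[C@@]4(C)[C@H]3C[C@@H]2C(C)C)ccc1O[Si](C)(C)C(C)(C)C | intermediate
27 | 3α,4α-epoxy-10α-hydroxy-1αH,5βH-guaian-8β-yl 4-hydroxy-3-methoxybenzoate (CNP0136245.2) | COc1cc(C(=O)O[C@@H]2C[C@@](C)(O)[C@@H]3C[C@H]4O[C@@]4(C)[C@H]3C[C@@H]2C(C)C)ccc1O | target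

Total step count: 15. Longest linear sequence: 14 (steps 1–11 and 13–15).

Steps most likely to fail

1. Step 9 (key step).
   - What may go wrong: the zwitterion may be diverted into the 1,4-shift or into cleavage of the other cyclopropane bond, and the product enone may undergo secondary photolysis during long irradiation in the dilute wet medium.
   - Fallback: this sets out from 15. Irradiation in glacial acetic acid makes acetate the only nucleophile and should give 10α-acetoxy-8β-hydroxy-1αH-guai-4-en-3-one F1. Base would expel the tertiary acetate through the vinylogous enolate at C1, so the ester is removed reductively with LiAlH4 (THF, 0 °C). That reagent also reduces C3 from the open α face and gives 1αH-guai-4-ene-3β,8β,10α-triol F2. MnO2 (CH2Cl2, rt) then re-oxidises only the allylic C3 carbinol, and the route is rejoined at 17.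

2. Step 3.
   - What may go wrong: hydrogen abstraction may be sluggish or unselective (attack at the vinylic methyl group), the ketal may be lost, or the new ketone may enolise with erosion of the isopropyl-bearing centre.
   - Fallback: this sets out from 2 and replaces steps 2–5.
     - Soft enolisation toward C4 (TBSOTf, Et3N, CH2Cl2, 0 °C to rt) would give the through-conjugated silyl dienol ether F3.
     - mCPBA (CH2Cl2, −20 °C; vinylogous Rubottom oxidation) attacks the distal double bond anti to the isopropyl group and gives the dienol ether epoxide F4.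
     - On aqueous acidic work-up this epoxide collapses to the trans γ-hydroxy enone F5.
     - A Mitsunobu reaction (4-nitrobenzoic acid, PPh3, DIAD, THF) inverts the carbinol to the cis 4-nitrobenzoate F6. Elimination is held back because C3 is sp2 and H5 is syn to the leaving group.
     - Methanolysis (K2CO3, MeOH, 0 °C) frees the cis γ-hydroxy enone F7.
     - Hydrogenation (H2, Pd/C, EtOAc) rejoins the route at 7.

3. Step 14.
   - What may go wrong: facial selectivity of the oxygen transfer to the trisubstituted alkene may be poor.
   - Fallback: this sets out from 25. NBS in aqueous THF (0 °C) places the halonium ion on whichever face electrophiles prefer. If that is the β face, water opens it anti at the tertiary C4 and gives the 3β-bromo-4α-hydroxy bromohydrin F8. DBU (CH2Cl2, rt) then closes the ring by internal SN2 displacement at C3. The facial outcome of a direct oxygen transfer is thereby reversed, and the route is rejoined at 26.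

Further compounds
F1 | step 9 | 10α-acetoxy-8β-hydroxy-1αH-guai-4-en-3-one | O[C@@H]1C[C@@](C)(OC(C)=O)[C@@H]2CC(=O)C(C)=C2C[C@@H]1C(C)C
F2 | step 9 | 1αH-guai-4-ene-3β,8β,10α-triol | O[C@@H]1C[C@@](C)(O)[C@@H]2C[C@H](O)C(C)=C2C[C@@H]1C(C)C
F3 | step 3 | tert-butyl-dimethyl-{[(5R)-2-methyl-5-(propan-2-yl)cyclohexa-1,3-dien-1-yl]oxy}silane | CC1=C(O[Si](C)(C)C(C)(C)C)C[C@H](C(C)C)C=C1
F4 | step 3 | 3,4-epoxide of F3, oxygen anti to isopropyl | CC1=C(O[Si](C)(C)C(C)(C)C)C[C@H](C(C)C)[C@H]2O[C@@H]12
F5 | step 3 | (4R,5R)-4-hydroxy-2-methyl-5-(propan-2-yl)cyclohex-2-en-1-one | O[C@H]1C=C(C)C(=O)C[C@@H]1C(C)C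
F6 | step 3 | (4S,5R)-2-methyl-4-(4-nitrobenzoyloxy)-5-(propan-2-yl)cyclohex-2-en-1-one | O=C(O[C@@H]1C=C(C)C(=O)C[C@@H]1C(C)C)c1ccc(cc1)[N+](=O)[O-]
F7 | step 3 | (4S,5R)-4-hydroxy-2-methyl-5-(propan-2-yl)cyclohex-2-en-1-one | O[C@@H]1C=C(C)C(=O)C[C@@H]1C(C)C
F8 | step 14 | 3β-bromo-4α,10α-dihydroxy-1αH,5βH-guaian-8β-yl 4-(tert-butyldimethylsilyloxy)-3-methoxybenzoate | COc1cc(C(=O)O[C@@H]2C[C@@](C)(O)[C@@H]3C[C@H](Br)[C@@](C)(O)[C@H]3C[C@@H]2C(C)C)ccc1O[Si](C)(C)C(C)(C)C
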